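**Retrosynthetic overview**
1. Target 42 ⇐ hydrolysis of enol ether, ketal and silyl ether ⇐ Stille acetyl equivalent on a vinyl triflate and α-methylenation of the unit A lactone ⇐ spiro β-keto lactone 36.
2. 36 ⇐ intramolecular Claisen acylation (C3–C11') of a Weinreb amide that was put on the C1 ketone of keto bis-lactone 33 by aldol addition (C1–C2).
3. Key union: 33 ⇐ intermolecular Mukaiyama–Michael addition (C11'–C13') of the unit B ketene silyl acetal 31 to the unit A α-methylene ketone 15.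
4. 15 and 31 ⇐ mirror-image keto lactones 12 and 26 ⇐ mirror-image lactones 7 and 21, both from one monoacetate 4 of meso cyclohept-2-ene-1,4-diol (Johnson–Claisen versus Ireland–Claisen).
5. Ring order: seven-membered carbocycles come from cyclohepta-1,3-diene; the two γ-lactones are closed next (steps 4 and 11); the spiro cyclohexene ring is closed last (step 21).

**Conventions and assumptions**
- Monomers carry cyclohepta[b]furan-2-one locants (O1, C2, C3, C3a, C4–C8, C8a). Dimers carry target locants: unit A (half with the tertiary alcohol) has C1 (carbinol), C2/C3 (enone CH and acyl-bearing carbon), C5 (ring-fusion CH), C10 (CHMe), C11 (lactone α-carbon); unit B is primed, C11' is the spiro carbon and C13' the CH2 between C11' and C5. Monomer C5, C6, C7, C3 become dimer C5, C1, C10, C11.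
- LacB = (3aS,7R,8aS)-7-methyl-6-[2-(2-methyl-1,3-dioxolan-2-yl)ethyl]-2-oxo-3,3a,4,7,8,8a-hexahydro-2H-cyclohepta[b]furan-3-yl; its C3 is a mixture of epimers until step 21.
- Assumption 1: the SMILES is taken literally; unit A is then (7R,8R,10S) and unit B (7'S,8'S,10'R), so the two lactone halves are made as mirror-image building blocks.
- Assumption 2: the lipase gives monoacetate 4 as drawn; if it gives the mirror image, the step 3–4 and step 9–11 sequences simply exchange the series they feed.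

**Route**

Step 1
Reactants: 1 cyclohepta-1,3-diene
Product: 3 cis-cyclohept-2-ene-1,4-diol, via endoperoxide 2 (not isolated)
Conditions: O2, tetraphenylporphyrin (cat.), hν, CH2Cl2, 0 °C; then Zn, AcOH, 0→23 °C
Reagents that add atoms: dioxygen, O=O
Why: Singlet-oxygen [4+2] cycloaddition gives the bridged endoperoxide and O–O reduction leaves both C–O bonds on one face, so the diol is cis (meso).

Step 2
Reactants: 3 cis-cyclohept-2-ene-1,4-diol
Product: 4 (1R,4S)-4-hydroxycyclohept-2-en-1-yl acetate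
Conditions: Burkholderia cepacia lipase (lipase PS), vinyl acetate, MTBE, 23 °C
Reagents that add atoms: vinyl acetate, C=COC(C)=O
Why: Enzymatic desymmetrisation by irreversible transesterification acylates one enantiotopic hydroxyl of the meso diol and so fixes both carbinol centres.

Step 3
Reactants: 4 (1R,4S)-4-hydroxycyclohept-2-en-1-yl acetate
Product: 5 ethyl 2-[(1S,7R)-7-acetoxycyclohept-2-en-1-yl]acetate
Conditions: MeC(OEt)3, EtCO2H (cat.), 140 °C, EtOH distilled off
Reagents that add atoms: triethyl orthoacetate, CC(OCC)(OCC)OCC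
Why: Johnson–Claisen rearrangement; the suprafacial [3,3] shift delivers CH2CO2Et to the alkene carbon on the face of the departing C–O bond, that is cis to the neighbouring acetoxy group.

Step 4
Reactants: 5 ethyl 2-[(1S,7R)-7-acetoxycyclohept-2-en-1-yl]acetate
Product: 7 (3aS,8aR)-3,3a,6,7,8,8a-hexahydro-2H-cyclohepta[b]furan-2-one, via hydroxy ester 6 (not isolated)
Conditions: K2CO3, EtOH, 23 °C; then TsOH·H2O (cat.), PhMe, 60 °C
Reagents that add atoms: none
Why: Transesterification removes the acetate and the cis γ-hydroxy ester lactonises to the cis-fused γ-lactone without touching a stereocentre.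

Step 5
Reactants: 7 (3aS,8aR)-3,3a,6,7,8,8a-hexahydro-2H-cyclohepta[b]furan-2-one
Product: 8 (3aS,8aR)-3,3a,8,8a-tetrahydro-2H-cyclohepta[b]furan-2,6(7H)-dione
Conditions: t-BuOOH, Rh2(C6H10NO)4 (dirhodium tetracaprolactamate, 1 mol %), K2CO3, CH2Cl2, 23 °C
Reagents that add atoms: tert-butyl hydroperoxide, CC(C)(C)OO
Why: Radical allylic oxidation attacks the only allylic CH2 (C6), because the tertiary ring-fusion C–H is hindered and its oxidation would need bonding at the hindered alkene terminus.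

Step 6
Reactants: 8 (3aS,8aR)-3,3a,8,8a-tetrahydro-2H-cyclohepta[b]furan-2,6(7H)-dione
Product: 11 (3aS,8aR)-7-methylidene-3,3a,8,8a-tetrahydro-2H-cyclohepta[b]furan-2,6(7H)-dione, via Mannich base 9 (not isolated), via methiodide 10 (not isolated)
Conditions: LiN(i-Pr)2 (1.05 equiv), THF, −78 °C; [Me2N=CH2]I, −78→23 °C; then MeI, MeOH, 23 °C; then aq. NaHCO3, CH2Cl2
Reagents that add atoms: N,N-dimethylmethyleneiminium iodide (Eschenmoser's salt), C=[N+](C)C.[I-]
Why: Kinetic deprotonation of the enone can only occur at the α'-CH2 (C7), the enolate undergoes a Mannich reaction and Hofmann-type elimination of the quaternised amine gives the exocyclic methylene, which is used at once.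

Step 7
Reactants: 11 (3aS,8aR)-7-methylidene-3,3a,8,8a-tetrahydro-2H-cyclohepta[b]furan-2,6(7H)-dione
Product: 12 (3aR,7S,8aR)-7-methylhexahydro-2H-cyclohepta[b]furan-2,6(3H)-dione
Conditions: H2 (1 atm), Rh/Al2O3 (5 %), EtOAc, 23 °C
Reagents that add atoms: none
Why: Heterogeneous hydrogenation saturates both C=C bonds and delivers hydrogen to C7 from the convex face of the cis-fused bicycle (the face of H-3a and H-8a), which places the methyl cis to the lactone oxygen.

Step 8
Reactants: 12 (3aR,7S,8aR)-7-methylhexahydro-2H-cyclohepta[b]furan-2,6(3H)-dione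
Product: 15 (3aR,7S,8aR)-7-methyl-5-methylidenehexahydro-2H-cyclohepta[b]furan-2,6(3H)-dione, via Mannich base 13 (not isolated), via methiodide 14 (not isolated)
Conditions: LiN(i-Pr)2 (1.05 equiv), THF, −78 °C; [Me2N=CH2]I, −78→23 °C; then MeI, MeOH, 23 °C; then aq. NaHCO3, CH2Cl2
Reagents that add atoms: N,N-dimethylmethyleneiminium iodide (Eschenmoser's salt), C=[N+](C)C.[I-]
Why: The kinetic enolate forms at the less substituted C5 (the C7 stereocentre and the less acidic lactone CH2 are untouched), and Mannich reaction then elimination give the α-methylene ketone whose new CH2 becomes C13'.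

Step 9
Reactants: 4 (1R,4S)-4-hydroxycyclohept-2-en-1-yl acetate
Product: 16 (1R,4S)-4-[(tert-butyldimethylsilyl)oxy]cyclohept-2-en-1-yl acetate
Conditions: TBSCl, imidazole, DMF, 23 °C
Reagents that add atoms: tert-butyldimethylsilyl chloride, CC(C)(C)[Si](C)(C)Cl
Why: Silylation blocks the free hydroxyl so that the acetate oxygen becomes the Claisen donor, which leads into the mirror-image series.

Step 10
Reactants: 16 (1R,4S)-4-[(tert-butyldimethylsilyl)oxy]cyclohept-2-en-1-yl acetate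
Product: 19 2-[(1R,7S)-7-[(tert-butyldimethylsilyl)oxy]cyclohept-2-en-1-yl]acetic acid, via ketene silyl acetal 17 (not isolated), via silyl ester 18 (not isolated)
Conditions: LiN(i-Pr)2, Me3SiCl, THF, −78 °C; then 65 °C; then H2O
Reagents that add atoms: none
Why: Ireland–Claisen rearrangement of the allylic acetate; the suprafacial [3,3] shift puts the CH2CO2H group cis to the silyloxy group on the adjacent carbon.

Step 11
Reactants: 19 2-[(1R,7S)-7-[(tert-butyldimethylsilyl)oxy]cyclohept-2-en-1-yl]acetic acid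
Product: 21 (3aR,8aS)-3,3a,6,7,8,8a-hexahydro-2H-cyclohepta[b]furan-2-one, via hydroxy acid 20 (not isolated)
Conditions: 3 M HCl, THF, 50 °C
Reagents that add atoms: none
Why: Acidic desilylation and lactonisation of the cis γ-hydroxy acid give the enantiomer of 7.

Step 12
Reactants: 21 (3aR,8aS)-3,3a,6,7,8,8a-hexahydro-2H-cyclohepta[b]furan-2-one
Product: 22 (3aR,8aS)-3,3a,8,8a-tetrahydro-2H-cyclohepta[b]furan-2,6(7H)-dione
Conditions: t-BuOOH, Rh2(C6H10NO)4 (1 mol %), K2CO3, CH2Cl2, 23 °C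
Reagents that add atoms: tert-butyl hydroperoxide, CC(C)(C)OO
Why: Same radical allylic oxidation of the single allylic CH2 as in step 5.

Step 13
Reactants: 22 (3aR,8aS)-3,3a,8,8a-tetrahydro-2H-cyclohepta[b]furan-2,6(7H)-dione
Product: 25 (3aR,8aS)-7-methylidene-3,3a,8,8a-tetrahydro-2H-cyclohepta[b]furan-2,6(7H)-dione, via Mannich base 23 (not isolated), via methiodide 24 (not isolated)
Conditions: LiN(i-Pr)2 (1.05 equiv), THF, −78 °C; [Me2N=CH2]I, −78→23 °C; then MeI, MeOH, 23 °C; then aq. NaHCO3, CH2Cl2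
Reagents that add atoms: N,N-dimethylmethyleneiminium iodide (Eschenmoser's salt), C=[N+](C)C.[I-]
Why: Same α'-selective Mannich reaction and elimination as in step 6.

Step 14
Reactants: 25 (3aR,8aS)-7-methylidene-3,3a,8,8a-tetrahydro-2H-cyclohepta[b]furan-2,6(7H)-dione
Product: 26 (3aS,7R,8aS)-7-methylhexahydro-2H-cyclohepta[b]furan-2,6(3H)-dione
Conditions: H2 (1 atm), Rh/Al2O3 (5 %), EtOAc, 23 °C
Reagents that add atoms: none
Why: Convex-face hydrogenation as in step 7 sets the methyl cis to the lactone oxygen and gives the enantiomer of 12.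

Step 15
Reactants: 26 (3aS,7R,8aS)-7-methylhexahydro-2H-cyclohepta[b]furan-2,6(3H)-dione
Product: 27 (3aS,7R,8aS)-7-methyl-2-oxo-3,3a,4,7,8,8a-hexahydro-2H-cyclohepta[b]furan-6-yl trifluoromethanesulfonate
Conditions: LiN(i-Pr)2 (1.05 equiv), THF, −78 °C; PhNTf2, −78→0 °C
Reagents that add atoms: N-phenylbis(trifluoromethanesulfonimide), O=S(=O)(N(c1ccccc1)S(=O)(=O)C(F)(F)F)C(F)(F)F
Why: O-Triflation of the kinetic enolate (deprotonation at CH2, not at CHMe) fixes the C5=C6 double bond and leaves the C7 stereocentre untouched.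

Step 16
Reactants: 27 (3aS,7R,8aS)-7-methyl-2-oxo-3,3a,4,7,8,8a-hexahydro-2H-cyclohepta[b]furan-6-yl trifluoromethanesulfonate; 28 2-(2-bromoethyl)-2-methyl-1,3-dioxolane
Product: 30 (3aS,7R,8aS)-7-methyl-6-[2-(2-methyl-1,3-dioxolan-2-yl)ethyl]-3,3a,4,7,8,8a-hexahydro-2H-cyclohepta[b]furan-2-one, via organozinc bromide 29 (not isolated)
Conditions: 28, Zn, LiCl, THF, 40 °C; then 27, PdCl2(dppf) (5 mol %), THF, 50 °C
Reagents that add atoms: none
Why: Negishi sp3–sp2 cross-coupling of the alkylzinc reagent with the vinyl triflate installs the protected 3-oxobutyl chain with retention of the alkene position and tolerates the lactone.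

Step 17
Reactants: 30 (3aS,7R,8aS)-7-methyl-6-[2-(2-methyl-1,3-dioxolan-2-yl)ethyl]-3,3a,4,7,8,8a-hexahydro-2H-cyclohepta[b]furan-2-one
Product: 31 tert-butyldimethylsilyl ketene acetal of 30 (2-silyloxy-3a,4,7,8-tetrahydro-8aH-cyclohepta[b]furan with C2=C3 double bond; 3aS,7R,8aS)
Conditions: LiN(i-Pr)2, THF, −78 °C; TBSCl, DMPU, −78→0 °C; non-aqueous work-up
Reagents that add atoms: tert-butyldimethylsilyl chloride, CC(C)(C)[Si](C)(C)Cl
Why: The lactone CH2 is the only acidic site and O-silylation of its enolate gives the nucleophile for the uncatalysed Mukaiyama–Michael reaction.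

Step 18
Reactants: 31 tert-butyldimethylsilyl ketene acetal of 30; 15 (3aR,7S,8aR)-7-methyl-5-methylidenehexahydro-2H-cyclohepta[b]furan-2,6(3H)-dione
Product: 33 (3aR,5S,7S,8aR)-5-(LacB-methyl)-7-methylhexahydro-2H-cyclohepta[b]furan-2,6(3H)-dione, via silyl enol ether 32 (not isolated)
Conditions: MeCN, 40 °C; then Bu4NF, AcOH, THF, −78→0 °C
Reagents that add atoms: none
Why: Uncatalysed Mukaiyama–Michael addition of the ketene silyl acetal to the s-cis exocyclic enone forms the C11'–C13' bond with silyl transfer to a regiodefined enol ether, and buffered fluoride then protonates the enolate at C5 from the face opposite the fused lactone and the C7 methyl (C5 S); the lactone α-carbon C11' is left as a mixture and is re-enolised in step 21.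

Step 19
Reactants: 33 (3aR,5S,7S,8aR)-5-(LacB-methyl)-7-methylhexahydro-2H-cyclohepta[b]furan-2,6(3H)-dione
Product: 34 2-[(3aR,5S,6S,7S,8aR)-6-hydroxy-5-(LacB-methyl)-7-methyl-2-oxooctahydro-2H-cyclohepta[b]furan-6-yl]-N-methoxy-N-methylacetamide
Conditions: MeC(O)N(OMe)Me, LiN(i-Pr)2, THF, −78 °C; CeCl3, −78 °C; then 33, −78 °C; aq. NH4Cl
Reagents that add atoms: N-methoxy-N-methylacetamide, CC(=O)N(C)OC
Why: Aldol-type 1,2-addition of the cerium amide enolate (cerium suppresses enolisation of the hindered ketone and lactones react more slowly) occurs on the face of H-5 and H-7, anti to both α-substituents and the lactone, so the new hydroxyl is cis to them.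

Step 20
Reactants: 34 the β-hydroxy Weinreb amide
Product: 35 triethylsilyl ether of 34 (6-OSiEt3)
Conditions: Et3SiOTf, 2,6-lutidine, CH2Cl2, −78→0 °C
Reagents that add atoms: triethylsilyl trifluoromethanesulfonate, CC[Si](CC)(CC)OS(=O)(=O)C(F)(F)F
Why: Silylation of the tertiary alcohol prevents retro-aldol cleavage in the following base steps; the ketone-derived dioxolane is stable to these conditions.

Step 21
Reactants: 35 triethylsilyl ether of 34
Product: 36 spiro β-keto lactone (target skeleton with C1–OSiEt3, C2 H2, C3 ketone, spiro C11' as in the target, saturated unit A lactone, side-chain ketone as dioxolane)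
Conditions: LiN(SiMe3)2 (3 equiv), THF, −78→0 °C; aq. NH4Cl
Reagents that add atoms: none
Why: Intramolecular Claisen (Dieckmann-type) acylation: the silylamide enolises lactones but not the amide, only the unit B lactone enolate reaches the Weinreb carbonyl through a six-membered transition state, and acylation on its convex face (anti to the cycloheptene ring) sets the spiro carbon C11' while the chelated tetrahedral intermediate prevents over-reaction.

Step 22
Reactants: 36 spiro β-keto lactone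
Product: 37 vinyl triflate of 36 (C2=C3–OTf)
Conditions: KN(SiMe3)2 (1.1 equiv), THF, −78 °C; N-(5-chloropyridin-2-yl)bis(trifluoromethanesulfonimide) (Comins' reagent), −78 °C
Reagents that add atoms: Comins' reagent, O=S(=O)(N(c1ccc(Cl)cn1)S(=O)(=O)C(F)(F)F)C(F)(F)F
Why: Enol triflate formation is regiospecific because only C2 carries α-hydrogens, and trapping at −78 °C avoids β-elimination of the silyloxy group.

Step 23
Reactants: 37 vinyl triflate of 36
Product: 40 α-methylene lactone vinyl triflate (37 with C11=CH2 in unit A), via Mannich base 38 (not isolated), via methiodide 39 (not isolated)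
Conditions: LiN(i-Pr)2 (1.1 equiv), THF, −78 °C; [Me2N=CH2]I, −78→23 °C; then MeI, MeOH, 23 °C; then aq. NaHCO3, CH2Cl2
Reagents that add atoms: N,N-dimethylmethyleneiminium iodide (Eschenmoser's salt), C=[N+](C)C.[I-]
Why: The unit A lactone CH2 is now the only acidic C–H, so Mannich reaction and elimination (α-methylenation) are site-selective.

Step 24
Reactants: 40 α-methylene lactone vinyl triflate
Product: 41 2-ethoxydiene (C3 carries C(OEt)=CH2)
Conditions: Bu3SnC(OEt)=CH2, Pd(PPh3)4 (10 mol %), LiCl, CuI (cat.), THF, 65 °C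
Reagents that add atoms: tributyl(1-ethoxyvinyl)stannane, CCOC(=C)[Sn](CCCC)(CCCC)CCCC
Why: Stille coupling of the hindered vinyl triflate with an acetyl anion equivalent builds the C3–C4 bond without touching any stereocentre.

Step 25
Reactants: 41 2-ethoxydiene
Product: 42 target CNP0195550.2
Conditions: 1 M HCl, THF, 23 °C
Reagents that add atoms: water, O
Why: Acid hydrolysis converts the enol ether into the conjugated methyl ketone, the dioxolane into the side-chain ketone and the silyl ether into the tertiary alcohol, with no stereocentre affected.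

**Compound list**
1 | cyclohepta-1,3-diene | C1=CC=CCCC1 | starting material
2 | 6,7-dioxabicyclo[3.2.2]non-8-ene (meso endoperoxide) | O1[C@@H]2CCC[C@H](O1)C=C2 | intermediate
3 | cis-cyclohept-2-ene-1,4-diol (meso) | O[C@@H]1CCC[C@H](O)C=C1 | intermediate
4 | (1R,4S)-4-hydroxycyclohept-2-en-1-yl acetate | CC(=O)O[C@@H]1CCC[C@H](O)C=C1 | intermediate
5 | ethyl 2-[(1S,7R)-7-acetoxycyclohept-2-en-1-yl]acetate | CCOC(=O)C[C@H]1C=CCCC[C@H]1OC(C)=O | intermediate
6 | ethyl 2-[(1S,7R)-7-hydroxycyclohept-2-en-1-yl]acetate | CCOC(=O)C[C@H]1C=CCCC[C@H]1O | intermediate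
7 | (3aS,8aR)-3,3a,6,7,8,8a-hexahydro-2H-cyclohepta[b]furan-2-one | O=C1C[C@H]2C=CCCC[C@H]2O1 | intermediate
8 | (3aS,8aR)-3,3a,8,8a-tetrahydro-2H-cyclohepta[b]furan-2,6(7H)-dione | O=C1C[C@H]2C=CC(=O)CC[C@H]2O1 | intermediate
9 | 7-[(dimethylamino)methyl] derivative of 8 (C7 epimers) | O=C1C[C@H]2C=CC(=O)C(CN(C)C)C[C@H]2O1 | intermediate
10 | trimethylammonium iodide from 9 | O=C1C[C@H]2C=CC(=O)C(C[N+](C)(C)C)C[C@H]2O1.[I-] | intermediate
11 | (3aS,8aR)-7-methylidene-3,3a,8,8a-tetrahydro-2H-cyclohepta[b]furan-2,6(7H)-dione | O=C1C[C@H]2C=CC(=O)C(=C)C[C@H]2O1 | intermediate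
12 | (3aR,7S,8aR)-7-methylhexahydro-2H-cyclohepta[b]furan-2,6(3H)-dione | O=C1C[C@H]2CCC(=O)[C@@H](C)C[C@H]2O1 | intermediate
13 | 5-[(dimethylamino)methyl] derivative of 12 (C5 epimers) | O=C1C[C@H]2CC(CN(C)C)C(=O)[C@@H](C)C[C@H]2O1 | intermediate
14 | trimethylammonium iodide from 13 | O=C1C[C@H]2CC(C[N+](C)(C)C)C(=O)[C@@H](C)C[C@H]2O1.[I-] | intermediate
15 | (3aR,7S,8aR)-7-methyl-5-methylidenehexahydro-2H-cyclohepta[b]furan-2,6(3H)-dione | O=C1C[C@H]2CC(=C)C(=O)[C@@H](C)C[C@H]2O1 | intermediate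
16 | (1R,4S)-4-[(tert-butyldimethylsilyl)oxy]cyclohept-2-en-1-yl acetate | CC(=O)O[C@@H]1CCC[C@H](O[Si](C)(C)C(C)(C)C)C=C1 | intermediate
17 | trimethylsilyl ketene acetal of 16 | C=C(O[Si](C)(C)C)O[C@@H]1CCC[C@H](O[Si](C)(C)C(C)(C)C)C=C1 | intermediate
18 | trimethylsilyl ester of 19 | C[Si](C)(C)OC(=O)C[C@@H]1C=CCCC[C@@H]1O[Si](C)(C)C(C)(C)C | intermediate
19 | 2-[(1R,7S)-7-[(tert-butyldimethylsilyl)oxy]cyclohept-2-en-1-yl]acetic acid | OC(=O)C[C@@H]1C=CCCC[C@@H]1O[Si](C)(C)C(C)(C)C | intermediate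
20 | 2-[(1R,7S)-7-hydroxycyclohept-2-en-1-yl]acetic acid | OC(=O)C[C@@H]1C=CCCC[C@@H]1O | intermediate
21 | (3aR,8aS)-3,3a,6,7,8,8a-hexahydro-2H-cyclohepta[b]furan-2-one | O=C1C[C@@H]2C=CCCC[C@@H]2O1 | intermediate
22 | (3aR,8aS)-3,3a,8,8a-tetrahydro-2H-cyclohepta[b]furan-2,6(7H)-dione | O=C1C[C@@H]2C=CC(=O)CC[C@@H]2O1 | intermediate
23 | 7-[(dimethylamino)methyl] derivative of 22 (C7 epimers) | O=C1C[C@@H]2C=CC(=O)C(CN(C)C)C[C@@H]2O1 | intermediate
24 | trimethylammonium iodide from 23 | O=C1C[C@@H]2C=CC(=O)C(C[N+](C)(C)C)C[C@@H]2O1.[I-] | intermediate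
25 | (3aR,8aS)-7-methylidene-3,3a,8,8a-tetrahydro-2H-cyclohepta[b]furan-2,6(7H)-dione | O=C1C[C@@H]2C=CC(=O)C(=C)C[C@@H]2O1 | intermediate
26 | (3aS,7R,8aS)-7-methylhexahydro-2H-cyclohepta[b]furan-2,6(3H)-dione | O=C1C[C@@H]2CCC(=O)[C@H](C)C[C@@H]2O1 | intermediate
27 | (3aS,7R,8aS)-7-methyl-2-oxo-3,3a,4,7,8,8a-hexahydro-2H-cyclohepta[b]furan-6-yl trifluoromethanesulfonate | O=C1C[C@@H]2CC=C(OS(=O)(=O)C(F)(F)F)[C@H](C)C[C@@H]2O1 | intermediate
28 | 2-(2-bromoethyl)-2-methyl-1,3-dioxolane | CC1(CCBr)OCCO1 | starting material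
29 | bromo[2-(2-methyl-1,3-dioxolan-2-yl)ethyl]zinc | CC1(CC[Zn]Br)OCCO1 | intermediate
30 | (3aS,7R,8aS)-7-methyl-6-[2-(2-methyl-1,3-dioxolan-2-yl)ethyl]-3,3a,4,7,8,8a-hexahydro-2H-cyclohepta[b]furan-2-one | O=C1C[C@@H]2CC=C(CCC3(C)OCCO3)[C@H](C)C[C@@H]2O1 | intermediate
31 | tert-butyldimethylsilyl ketene acetal of 30 | CC(C)(C)[Si](C)(C)OC1=C[C@@H]2CC=C(CCC3(C)OCCO3)[C@H](C)C[C@@H]2O1 | intermediate
32 | tert-butyldimethylsilyl enol ether of 33 (C5=C6 enol ether of the unit A ring; LacB C3 epimers) | O=C1C[C@H]2CC(CC3C(=O)O[C@H]4C[C@@H](C)C(CCC5(C)OCCO5)=CC[C@@H]34)=C(O[Si](C)(C)C(C)(C)C)[C@@H](C)C[C@H]2O1 | intermediate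
33 | (3aR,5S,7S,8aR)-5-(LacB-methyl)-7-methylhexahydro-2H-cyclohepta[b]furan-2,6(3H)-dione | O=C1C[C@H]2C[C@@H](CC3C(=O)O[C@H]4C[C@@H](C)C(CCC5(C)OCCO5)=CC[C@@H]34)C(=O)[C@@H](C)C[C@H]2O1 | intermediate
34 | 2-[(3aR,5S,6S,7S,8aR)-6-hydroxy-5-(LacB-methyl)-7-methyl-2-oxooctahydro-2H-cyclohepta[b]furan-6-yl]-N-methoxy-N-methylacetamide (OH cis to the 7-methyl and the C5 chain) | O=C1C[C@H]2C[C@@H](CC3C(=O)O[C@H]4C[C@@H](C)C(CCC5(C)OCCO5)=CC[C@@H]34)[C@](O)(CC(=O)N(C)OC)[C@@H](C)C[C@H]2O1 | intermediate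
35 | triethylsilyl ether of 34 | O=C1C[C@H]2C[C@@H](CC3C(=O)O[C@H]4C[C@@H](C)C(CCC5(C)OCCO5)=CC[C@@H]34)[C@](O[Si](CC)(CC)CC)(CC(=O)N(C)OC)[C@@H](C)C[C@H]2O1 | intermediate
36 | spiro β-keto lactone: target skeleton with C1–OSiEt3, C2 H2, C3 ketone, saturated unit A lactone, dioxolane-protected side chain; all stereocentres as in the target | C1C(=O)O[C@@H]2C[C@H](C)[C@@]3(O[Si](CC)(CC)CC)CC(=O)[C@]4(C[C@@H]3C[C@H]12)C(=O)O[C@H]1C[C@@H](C)C(CCC5(C)OCCO5)=CC[C@H]14 | intermediate
37 | vinyl triflate of 36 (C2=C3–OTf) | C1C(=O)O[C@@H]2C[C@H](C)[C@@]3(O[Si](CC)(CC)CC)C=C(OS(=O)(=O)C(F)(F)F)[C@]4(C[C@@H]3C[C@H]12)C(=O)O[C@H]1C[C@@H](C)C(CCC5(C)OCCO5)=CC[C@H]14 | intermediate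
38 | 37 with CH2NMe2 on C11 of the unit A lactone (C11 epimers) | CN(C)CC1C(=O)O[C@@H]2C[C@H](C)[C@@]3(O[Si](CC)(CC)CC)C=C(OS(=O)(=O)C(F)(F)F)[C@]4(C[C@@H]3C[C@H]12)C(=O)O[C@H]1C[C@@H](C)C(CCC5(C)OCCO5)=CC[C@H]14 | intermediate
39 | trimethylammonium iodide from 38 | C[N+](C)(C)CC1C(=O)O[C@@H]2C[C@H](C)[C@@]3(O[Si](CC)(CC)CC)C=C(OS(=O)(=O)C(F)(F)F)[C@]4(C[C@@H]3C[C@H]12)C(=O)O[C@H]1C[C@@H](C)C(CCC5(C)OCCO5)=CC[C@H]14.[I-] | intermediate
40 | α-methylene lactone vinyl triflate (37 with C11=CH2) | C=C1C(=O)O[C@@H]2C[C@H](C)[C@@]3(O[Si](CC)(CC)CC)C=C(OS(=O)(=O)C(F)(F)F)[C@]4(C[C@@H]3C[C@H]12)C(=O)O[C@H]1C[C@@H](C)C(CCC5(C)OCCO5)=CC[C@H]14 | intermediate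
41 | 2-ethoxydiene (40 with C(OEt)=CH2 in place of OTf) | C=C1C(=O)O[C@@H]2C[C@H](C)[C@@]3(O[Si](CC)(CC)CC)C=C(C(=C)OCC)[C@]4(C[C@@H]3C[C@H]12)C(=O)O[C@H]1C[C@@H](C)C(CCC5(C)OCCO5)=CC[C@H]14 | intermediate
42 | CNP0195550.2 | C=C1C(=O)O[C@@H]2C[C@H](C)[C@@]3(O)C=C(C(C)=O)[C@]4(C[C@@H]3C[C@H]12)C(=O)O[C@H]1C[C@@H](C)C(CCC(C)=O)=CC[C@H]14 | target

**Totals**
Total step count: 25. Longest linear sequence: 19 steps (1, 2, 9–25).

**Three steps most likely to fail**

Step 18 (union and C5 configuration). The Michael addition itself is favourable, but C5 is set by enolate protonation and the face preference of this flexible ring is not certain. Fallback, setting out from 30 and 12 and returning at 33: lactone 30 is α-methylenated (LiN(i-Pr)2; Eschenmoser's salt; MeI; NaHCO3) through the Mannich base F1 and its methiodide F2 to the α-methylene lactone F3. Ketone 12 is converted with LiN(i-Pr)2 at −78 °C into its kinetic lithium enolate F4, which is added to F3 at −78 °C and quenched cold to give 33. This is the Michael addition in the opposite polarity, so C5 is set in the carbon–carbon bond-forming event and the carbon enters on the face that the proton takes in step 18; whichever face the ring prefers, one of the two modes gives the required epimer.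

Step 19 (addition to the hindered, enolisable C1 ketone). The amide enolate may enolise the ketone or add with poor face selectivity. Fallback, setting out from 33 and returning at 35: vinylmagnesium bromide with CeCl3 at −78 °C gives the tertiary vinyl carbinol F5; Et3SiOTf and 2,6-lutidine give its silyl ether F6; 9-BBN then NaBO3 hydroborates only the terminal vinyl group to the primary alcohol F7; TEMPO and PhI(OAc)2 in wet MeCN oxidise it to the carboxylic acid F8; coupling with MeNHOMe·HCl and EDC·HCl gives 35.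

Step 21 (Dieckmann-type acylation forming the quaternary spiro carbon). The tertiary lactone enolate may be too hindered to attack the amide. Fallback, setting out from 33 and returning at 36: lithioacetonitrile with CeCl3 adds to the ketone to give the β-hydroxy nitrile F9; Et3SiOTf and 2,6-lutidine give the silyl ether F10; LiN(SiMe3)2 then closes the ring by Thorpe-type addition of the lactone enolate to the nitrile, giving the cyclic imine F11; buffered aqueous AcOH hydrolyses the imine to 36.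

**Further compounds**
F1 | step 18 | 3-[(dimethylamino)methyl] derivative of 30 (C3 epimers) | CN(C)CC1C(=O)O[C@H]2C[C@@H](C)C(CCC3(C)OCCO3)=CC[C@@H]12
F2 | step 18 | trimethylammonium iodide from F1 | C[N+](C)(C)CC1C(=O)O[C@H]2C[C@@H](C)C(CCC3(C)OCCO3)=CC[C@@H]12.[I-]
F3 | step 18 | (3aS,7R,8aS)-7-methyl-3-methylidene-6-[2-(2-methyl-1,3-dioxolan-2-yl)ethyl]-3,3a,4,7,8,8a-hexahydro-2H-cyclohepta[b]furan-2-one | C=C1C(=O)O[C@H]2C[C@@H](C)C(CCC3(C)OCCO3)=CC[C@@H]12
F4 | step 18 | lithium (3aR,7S,8aR)-7-methyl-2-oxo-3,3a,4,7,8,8a-hexahydro-2H-cyclohepta[b]furan-6-olate | O=C1C[C@H]2CC=C(O[Li])[C@@H](C)C[C@H]2O1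
F5 | step 19 | tertiary vinyl carbinol from 33 (6-hydroxy-6-vinyl; OH cis to the 7-methyl) | O=C1C[C@H]2C[C@@H](CC3C(=O)O[C@H]4C[C@@H](C)C(CCC5(C)OCCO5)=CC[C@@H]34)[C@](O)(C=C)[C@@H](C)C[C@H]2O1
F6 | step 19 | triethylsilyl ether of F5 | O=C1C[C@H]2C[C@@H](CC3C(=O)O[C@H]4C[C@@H](C)C(CCC5(C)OCCO5)=CC[C@@H]34)[C@](O[Si](CC)(CC)CC)(C=C)[C@@H](C)C[C@H]2O1
F7 | step 19 | primary alcohol from F6 (6-(2-hydroxyethyl)) | O=C1C[C@H]2C[C@@H](CC3C(=O)O[C@H]4C[C@@H](C)C(CCC5(C)OCCO5)=CC[C@@H]34)[C@](O[Si](CC)(CC)CC)(CCO)[C@@H](C)C[C@H]2O1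
F8 | step 19 | carboxylic acid from F7 (6-(carboxymethyl)) | O=C1C[C@H]2C[C@@H](CC3C(=O)O[C@H]4C[C@@H](C)C(CCC5(C)OCCO5)=CC[C@@H]34)[C@](O[Si](CC)(CC)CC)(CC(=O)O)[C@@H](C)C[C@H]2O1
F9 | step 21 | β-hydroxy nitrile from 33 (6-hydroxy-6-(cyanomethyl)) | O=C1C[C@H]2C[C@@H](CC3C(=O)O[C@H]4C[C@@H](C)C(CCC5(C)OCCO5)=CC[C@@H]34)[C@](O)(CC#N)[C@@H](C)C[C@H]2O1
F10 | step 21 | triethylsilyl ether of F9 | O=C1C[C@H]2C[C@@H](CC3C(=O)O[C@H]4C[C@@H](C)C(CCC5(C)OCCO5)=CC[C@@H]34)[C@](O[Si](CC)(CC)CC)(CC#N)[C@@H](C)C[C@H]2O1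
F11 | step 21 | cyclic imine (36 with C3=NH in place of C3=O) | C1C(=O)O[C@@H]2C[C@H](C)[C@@]3(O[Si](CC)(CC)CC)CC(=N)[C@]4(C[C@@H]3C[C@H]12)C(=O)O[C@H]1C[C@@H](C)C(CCC5(C)OCCO5)=CC[C@H]14
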